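**Retrosynthetic overview**
1. Target ⇐ one-pot hydrogenation of the chain alkene and hydrogenolysis of two benzyl ethers in a dibenzyl-protected (S)-17-aryl-heptadec-5-en-3-ol.
2. Aryl–C17 bond ⇐ B-alkyl Suzuki–Miyaura coupling of 1-bromo-3,5-bis(benzyloxy)benzene with the terminal alkene of (S)-heptadeca-5,16-dien-3-ol.
3. C3–C4 bond and the only stereocentre ⇐ chiral-phosphoric-acid-catalysed allylboration of propanal with a racemic α-(undec-10-enyl)allyl boronate, used enantioconvergently (key step).
4. That boronate ⇐ undec-10-enylmagnesium bromide plus (E)-3-chloropropenyl pinacol boronate (1,2-metallate shift).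
5. No ring is formed; the resorcinol ring is bought as its dibenzyl ether.

Assumption: the chloropropenyl boronate, the aryl bromide and the catalyst (R)-TRIP [(R)-3,3′-bis(2,4,6-triisopropylphenyl)-1,1′-binaphthyl-2,2′-diyl hydrogen phosphate] are bought, and the C5=C6 geometry of the alkenol intermediates is left as an E/Z mixture because the last step saturates that alkene.

**Step 1**
Reactants: 1 11-bromoundec-1-ene; 2 (E)-2-(3-chloroprop-1-en-1-yl)-4,4,5,5-tetramethyl-1,3,2-dioxaborolane
Product: 5 rac-4,4,5,5-tetramethyl-2-(tetradeca-1,13-dien-3-yl)-1,3,2-dioxaborolane, via undec-10-enylmagnesium bromide 3 (not isolated), via bromomagnesium borate complex 4 (not isolated)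
Conditions: Mg, THF, rt; then 2 (0.9 equiv), THF, −78 °C → rt
Reagents that add atoms: none
Why: The primary Grignard reagent adds to boron to give an ate complex, and on warming the alkyl group shifts from boron to the adjacent vinylic carbon while the allylic chloride leaves in an SN2′ sense (vinylogous Matteson-type 1,2-metallate rearrangement), giving the α-substituted allylboronate whose stereocentre is racemic and is destroyed in step 2.

**Step 2**
Reactants: 5 rac-4,4,5,5-tetramethyl-2-(tetradeca-1,13-dien-3-yl)-1,3,2-dioxaborolane; 6 propanal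
Product: 8 (3S)-heptadeca-5,16-dien-3-ol (5E/5Z mixture), via O-pinacolboryl ether 7 (not isolated)
Conditions: (R)-TRIP (5 mol%), 6 (2 equiv), 4 Å MS, toluene, −30 → 0 °C to full consumption of 5; aq. NaHCO3 work-up
Reagents that add atoms: none
Why: Proposed new method: an enantioconvergent, alkene-geometry-divergent chiral-phosphoric-acid-catalysed allylboration, in which the catalyst (P–OH hydrogen-bonded to a boronate oxygen, P=O to the formyl C–H) holds a closed chair Zimmerman–Traxler transition state and fixes attack on the Re face of propanal for both enantiomers of 5, one enantiomer placing its C3 chain pseudo-axial to give the (3S,5Z) alcohol and the other pseudo-equatorial to give the (3S,5E) alcohol, so that with the boronate as limiting reagent its racemic stereocentre becomes sp2, both halves converge on the (S)-carbinol and the E/Z mixture is erased in step 4; the closest known reactions are the chiral-phosphoric-acid-catalysed allylboration of aldehydes with unsubstituted allyl pinacol boronate and the phosphoric-acid-mediated kinetic resolution of racemic secondary allylboronates, which stops at half conversion of the reagent.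

**Step 3**
Reactants: 8 (3S)-heptadeca-5,16-dien-3-ol; 9 9-borabicyclo[3.3.1]nonane (9-BBN); 10 1-bromo-3,5-bis(benzyloxy)benzene
Product: 12 (3S)-17-[3,5-bis(benzyloxy)phenyl]heptadec-5-en-3-ol (5E/5Z mixture), via bis(9-BBN) adduct 11 (not isolated)
Conditions: 9 (2.2 equiv), THF, 0 °C → rt; then 10, Pd(dppf)Cl2 (5 mol%), 3 M aq. NaOH, THF, 65 °C
Reagents that add atoms: none
Why: 9-BBN hydroborates the monosubstituted terminal alkene far faster than the 1,2-disubstituted one (the hydroxyl is capped as its borinate by the second equivalent), and the primary B-alkyl-9-BBN then undergoes B-alkyl Suzuki–Miyaura coupling with the aryl bromide without touching the carbinol stereocentre.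

**Step 4**
Reactants: 12 (3S)-17-[3,5-bis(benzyloxy)phenyl]heptadec-5-en-3-ol
Product: 13 Hansfordiol C [5-[(15S)-15-hydroxyheptadecyl]benzene-1,3-diol]
Conditions: H2 (1 atm), 10% Pd/C, EtOAc–EtOH, rt
Reagents that add atoms: none
Why: Heterogeneous catalytic hydrogenation saturates the C5=C6 alkene of either geometry and hydrogenolyses both benzyl ethers in one operation, while the non-allylic, non-benzylic secondary carbinol keeps its (S) configuration.

**Compound list**
1 | 11-bromoundec-1-ene | C=CCCCCCCCCCBr | starting material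
2 | (E)-2-(3-chloroprop-1-en-1-yl)-4,4,5,5-tetramethyl-1,3,2-dioxaborolane | ClC/C=C/B1OC(C)(C)C(C)(C)O1 | starting material
3 | undec-10-enylmagnesium bromide | C=CCCCCCCCCC[Mg]Br | intermediate
4 | bromomagnesium [(E)-3-chloroprop-1-en-1-yl](undec-10-en-1-yl)pinacolatoborate | C=CCCCCCCCCC[B-]1(/C=C/CCl)OC(C)(C)C(C)(C)O1.[Mg+]Br | intermediate
5 | rac-4,4,5,5-tetramethyl-2-(tetradeca-1,13-dien-3-yl)-1,3,2-dioxaborolane | C=CC(CCCCCCCCCC=C)B1OC(C)(C)C(C)(C)O1 | intermediate
6 | propanal | CCC=O | starting material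
7 | 2-{[(3S)-heptadeca-5,16-dien-3-yl]oxy}-4,4,5,5-tetramethyl-1,3,2-dioxaborolane (5E/5Z mixture) | CC[C@H](OB1OC(C)(C)C(C)(C)O1)CC=CCCCCCCCCCC=C | intermediate
8 | (3S)-heptadeca-5,16-dien-3-ol (5E/5Z mixture) | CC[C@H](O)CC=CCCCCCCCCCC=C | intermediate
9 | 9-borabicyclo[3.3.1]nonane (9-BBN, handled as its dimer) | B1C2CCCC1CCC2 | starting material
10 | 1-bromo-3,5-bis(benzyloxy)benzene | Brc1cc(OCc2ccccc2)cc(OCc2ccccc2)c1 | starting material
11 | 9-{[(3S)-17-(9-borabicyclo[3.3.1]nonan-9-yl)heptadec-5-en-3-yl]oxy}-9-borabicyclo[3.3.1]nonane (5E/5Z mixture) | CC[C@H](OB1C2CCCC1CCC2)CC=CCCCCCCCCCCCB1C2CCCC1CCC2 | intermediate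
12 | (3S)-17-[3,5-bis(benzyloxy)phenyl]heptadec-5-en-3-ol (5E/5Z mixture) | CC[C@H](O)CC=CCCCCCCCCCCCc1cc(OCc2ccccc2)cc(OCc2ccccc2)c1 | intermediate
13 | Hansfordiol C, 5-[(15S)-15-hydroxyheptadecyl]benzene-1,3-diol | CC[C@H](O)CCCCCCCCCCCCCCc1cc(O)cc(O)c1 | target

**Totals**
Total step count: 4. Longest linear sequence: 4.

**Steps most likely to fail**

Step 2 (the proposed new reaction). The slower-reacting enantiomer of 5 may not react through the E-forming transition state at a useful rate, which caps the yield near 50 %. It may instead leak through the Si-face pathway and lower the ee; about 90 % ee is a reasonable expectation, to be raised by recrystallising 13. The facial sense is assigned by analogy with allyl pinacol boronate additions, and (S)-TRIP is used if it proves reversed.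

The fallback uses known chemistry only, sets out from 10 and comes back to the route at 13. Excess 1,13-tetradecadiene is mono-hydroborated with 9 to give 9-(tetradec-13-en-1-yl)-9-borabicyclo[3.3.1]nonane F1. This is coupled in the same flask with 10 (Pd(dppf)Cl2, aq. NaOH, THF, 65 °C) to give 1,3-bis(benzyloxy)-5-(tetradec-13-en-1-yl)benzene F2. Cross-metathesis of F2 with pent-1-en-3-one (Hoveyda–Grubbs II, CH2Cl2, 40 °C) gives (E)-17-[3,5-bis(benzyloxy)phenyl]heptadec-4-en-3-one F3. Corey–Bakshi–Shibata reduction with (R)-Me-CBS and BH3·SMe2 in toluene at −40 °C, in which the alkenyl group acts as the large substituent, gives (3S,4E)-17-[3,5-bis(benzyloxy)phenyl]heptadec-4-en-3-ol F4. Hydrogenation of F4 under the conditions of step 4 gives 13.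

Step 1. Direct SN2 attack of the Grignard reagent at the CH2Cl group, or a sluggish 1,2-shift of the magnesium borate, would give the linear alkenylboronate or return starting materials.

The fallback sets out from 1 and comes back at 5; it places the alkyl group on boron first and brings in the allyl unit as a carbenoid. Grignard reagent 3, made as in step 1, is quenched with 2-isopropoxy-4,4,5,5-tetramethyl-1,3,2-dioxaborolane to give 4,4,5,5-tetramethyl-2-(undec-10-en-1-yl)-1,3,2-dioxaborolane F5. LDA is then added to a mixture of F5 and allyl chloride in THF at −78 °C, so that (1-chloroprop-2-en-1-yl)lithium F6 is trapped as it forms as lithium (1-chloroprop-2-en-1-yl)(undec-10-en-1-yl)pinacolatoborate F7. On warming, F7 undergoes the Matteson-type 1,2-migration with loss of the α-chloride and gives 5.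

Step 3. Incomplete discrimination between the two alkenes, or interference of the free hydroxyl with the hydroboration or the coupling, would lower the yield on the most valuable intermediate.

The fallback sets out from 1 and comes back at 12; it installs the arene before the boron chemistry, so no chiral alkenol ever meets 9-BBN. Hydroboration of 1 with 9 gives 9-(11-bromoundecyl)-9-borabicyclo[3.3.1]nonane F8. This is coupled with 10 (Pd(dppf)Cl2, K3PO4, THF–DMF, 50 °C; the primary alkyl bromide is inert to this catalyst) to give 1,3-bis(benzyloxy)-5-(11-bromoundecyl)benzene F9. Magnesium in THF converts F9 into {11-[3,5-bis(benzyloxy)phenyl]undecyl}magnesium bromide F10, which adds to 2 as in step 1 to give bromomagnesium {11-[3,5-bis(benzyloxy)phenyl]undecyl}[(E)-3-chloroprop-1-en-1-yl]pinacolatoborate F11. After the 1,2-shift this gives rac-2-{14-[3,5-bis(benzyloxy)phenyl]tetradec-1-en-3-yl}-4,4,5,5-tetramethyl-1,3,2-dioxaborolane F12. Allylboration of 6 with F12 under the conditions of step 2 gives 2-({(3S)-17-[3,5-bis(benzyloxy)phenyl]heptadec-5-en-3-yl}oxy)-4,4,5,5-tetramethyl-1,3,2-dioxaborolane F13 and, after aqueous work-up, 12.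

**Further compounds**
F1 | step 2 | 9-(tetradec-13-en-1-yl)-9-borabicyclo[3.3.1]nonane | C=CCCCCCCCCCCCCB1C2CCCC1CCC2
F2 | step 2 | 1,3-bis(benzyloxy)-5-(tetradec-13-en-1-yl)benzene | C=CCCCCCCCCCCCCc1cc(OCc2ccccc2)cc(OCc2ccccc2)c1
F3 | step 2 | (E)-17-[3,5-bis(benzyloxy)phenyl]heptadec-4-en-3-one | CCC(=O)/C=C/CCCCCCCCCCCCc1cc(OCc2ccccc2)cc(OCc2ccccc2)c1
F4 | step 2 | (3S,4E)-17-[3,5-bis(benzyloxy)phenyl]heptadec-4-en-3-ol | CC[C@H](O)/C=C/CCCCCCCCCCCCc1cc(OCc2ccccc2)cc(OCc2ccccc2)c1
F5 | step 1 | 4,4,5,5-tetramethyl-2-(undec-10-en-1-yl)-1,3,2-dioxaborolane | C=CCCCCCCCCCB1OC(C)(C)C(C)(C)O1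
F6 | step 1 | (1-chloroprop-2-en-1-yl)lithium | [Li]C(Cl)C=C
F7 | step 1 | lithium (1-chloroprop-2-en-1-yl)(undec-10-en-1-yl)pinacolatoborate | C=CCCCCCCCCC[B-]1(C(Cl)C=C)OC(C)(C)C(C)(C)O1.[Li+]
F8 | step 3 | 9-(11-bromoundecyl)-9-borabicyclo[3.3.1]nonane | BrCCCCCCCCCCCB1C2CCCC1CCC2
F9 | step 3 | 1,3-bis(benzyloxy)-5-(11-bromoundecyl)benzene | BrCCCCCCCCCCCc1cc(OCc2ccccc2)cc(OCc2ccccc2)c1
F10 | step 3 | {11-[3,5-bis(benzyloxy)phenyl]undecyl}magnesium bromide | Br[Mg]CCCCCCCCCCCc1cc(OCc2ccccc2)cc(OCc2ccccc2)c1
F11 | step 3 | bromomagnesium {11-[3,5-bis(benzyloxy)phenyl]undecyl}[(E)-3-chloroprop-1-en-1-yl]pinacolatoborate | ClC/C=C/[B-]1(CCCCCCCCCCCc2cc(OCc3ccccc3)cc(OCc3ccccc3)c2)OC(C)(C)C(C)(C)O1.[Mg+]Br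
F12 | step 3 | rac-2-{14-[3,5-bis(benzyloxy)phenyl]tetradec-1-en-3-yl}-4,4,5,5-tetramethyl-1,3,2-dioxaborolane | C=CC(CCCCCCCCCCCc1cc(OCc2ccccc2)cc(OCc2ccccc2)c1)B1OC(C)(C)C(C)(C)O1
F13 | step 3 | 2-({(3S)-17-[3,5-bis(benzyloxy)phenyl]heptadec-5-en-3-yl}oxy)-4,4,5,5-tetramethyl-1,3,2-dioxaborolane | CC[C@H](OB1OC(C)(C)C(C)(C)O1)CC=CCCCCCCCCCCCc1cc(OCc2ccccc2)cc(OCc2ccccc2)c1
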